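**Strategy.** Everything rests on disconnecting C2 of the flavanone ring C from C1′ of its aryl ring B. C2 is the β-carbon of the O1–C2=C3–C4=O enone of a chromone, and C1′ sits between two unsubstituted carbons (C2′, C6′); hence an unhindered arylboronic acid that already carries the complete benzyl-protected 8-aryl-luteolin unit is added to 5,7-bis(benzyloxy)chromone under Pd(OCOCF3)2/(R)-t-BuPyOx catalysis. This one asymmetric conjugate addition joins both halves and sets the sole stereocentre (2S). The boronic acid arises from Suzuki coupling of 8-iodo-tetra-O-benzylluteolin with a bromo/chloro-differentiated catechol ring; hydrogenolysis of eight benzyl ethers finishes the route.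

Key step: step 9

Remark: the biaryl axis between flavone C8 and ring B carries only three ortho substituents and is taken as freely rotating, so C2 (S) is the only stereogenic element to control.

**Step 1**
Reactants: 1 luteolin
Product: 2 5,7-bis(benzyloxy)-2-[3,4-bis(benzyloxy)phenyl]-4H-chromen-4-one (tetra-O-benzylluteolin)
Conditions: BnBr (6 equiv), K2CO3, DMF, 80 °C
Reagents that add atoms: benzyl bromide, BrCc1ccccc1
Why: Williamson etherification of all four phenols; the hydrogen-bonded 5-OH is the slowest and is the reason for excess reagent and heating.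

**Step 2**
Reactants: 2 tetra-O-benzylluteolin
Product: 3 5,7-bis(benzyloxy)-2-[3,4-bis(benzyloxy)phenyl]-8-iodo-4H-chromen-4-one
Conditions: NIS (1.05 equiv), TFA (cat.), CH2Cl2/MeCN, 0 °C to rt
Reagents that add atoms: N-iodosuccinimide, O=C1CCC(=O)N1I
Why: Electrophilic aromatic iodination; in the fully O-alkylated flavone ring A is the most electron-rich ring, and C8 (flanked by O1 and 7-OBn) should be favoured over the more hindered C6 between two benzyloxy groups.

**Step 3**
Reactants: 4 3-bromo-5-chloro-2-hydroxybenzaldehyde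
Product: 6 3-bromo-5-chlorobenzene-1,2-diol, via aryl formate 5 (not isolated)
Conditions: 30% aq. H2O2, NaOH (1.1 equiv), H2O/THF, 0 °C to rt; then aq. HCl
Reagents that add atoms: hydrogen peroxide, OO
Why: Dakin oxidation: hydroperoxide adds to the aldehyde of the ortho-hydroxybenzaldehyde, aryl migration to oxygen gives formate 5, and this is saponified in the same flask to the catechol.

**Step 4**
Reactants: 6 3-bromo-5-chlorobenzene-1,2-diol
Product: 7 1,2-bis(benzyloxy)-3-bromo-5-chlorobenzene
Conditions: BnBr (2.4 equiv), K2CO3, DMF, 60 °C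
Reagents that add atoms: benzyl bromide, BrCc1ccccc1
Why: Williamson etherification of both catechol hydroxyls, which also protects the electron-rich catechol from oxidation.

**Step 5**
Reactants: 7 1,2-bis(benzyloxy)-3-bromo-5-chlorobenzene
Product: 8 2-[2,3-bis(benzyloxy)-5-chlorophenyl]-4,4,5,5-tetramethyl-1,3,2-dioxaborolane
Conditions: B2pin2, Pd(dppf)Cl2 (5 mol%), KOAc, 1,4-dioxane, 90 °C
Reagents that add atoms: bis(pinacolato)diboron, CC1(C)OB(OC1(C)C)B1OC(C)(C)C(C)(C)O1
Why: Miyaura borylation; oxidative addition of dppf-ligated zerovalent palladium is selective for C–Br over C–Cl, so the chloride survives as the latent boron site for the key step.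

**Step 6**
Reactants: 3 8-iodo-tetra-O-benzylluteolin; 8 aryl pinacol boronate
Product: 9 5,7-bis(benzyloxy)-8-[2,3-bis(benzyloxy)-5-chlorophenyl]-2-[3,4-bis(benzyloxy)phenyl]-4H-chromen-4-one
Conditions: Pd(PPh3)4 (10 mol%), K2CO3, DMF/H2O, 90 °C
Reagents that add atoms: none
Why: Suzuki–Miyaura coupling of the aryl iodide; the electron-rich aryl chloride is inert to the triphenylphosphine catalyst, and this type of 8-iodoflavone coupling to a tri-ortho-substituted biaryl is established in biflavone chemistry.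

**Step 7**
Reactants: 9 biaryl chloride
Product: 10 {3,4-bis(benzyloxy)-5-[5,7-bis(benzyloxy)-2-(3,4-bis(benzyloxy)phenyl)-4-oxo-4H-chromen-8-yl]phenyl}boronic acid
Conditions: B2(OH)4 (3 equiv), Pd(OAc)2 (5 mol%), XPhos (10 mol%), KOAc, EtOH/THF, 80 °C; aqueous work-up
Reagents that add atoms: tetrahydroxydiboron, OB(O)B(O)O
Why: Miyaura-type borylation of an aryl chloride with tetrahydroxydiboron gives the free boronic acid directly; the bulky electron-rich XPhos ligand allows oxidative addition into the deactivated C–Cl bond.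

**Step 8**
Reactants: 11 5,7-dihydroxy-4H-chromen-4-one
Product: 12 5,7-bis(benzyloxy)-4H-chromen-4-one
Conditions: BnBr (2.5 equiv), K2CO3, DMF, 70 °C
Reagents that add atoms: benzyl bromide, BrCc1ccccc1
Why: Williamson etherification; anhydrous carbonate avoids hydroxide attack at the unsubstituted C2 of the chromone.

**Step 9**
Reactants: 10 arylboronic acid; 12 5,7-bis(benzyloxy)chromone (2 equiv)
Product: 13 (2S)-5,7-bis(benzyloxy)-2-{3,4-bis(benzyloxy)-5-[5,7-bis(benzyloxy)-2-(3,4-bis(benzyloxy)phenyl)-4-oxo-4H-chromen-8-yl]phenyl}-2,3-dihydro-4H-chromen-4-one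
Conditions: Pd(OCOCF3)2 (10 mol%), (R)-t-BuPyOx (12 mol%), NH4PF6 (30 mol%), H2O (5 equiv), ClCH2CH2Cl, 60 °C
Reagents that add atoms: none
Why: Transmetalation of boronic acid 10 to the cationic PyOx-ligated divalent palladium centre gives an aryl–palladium species that inserts the C2=C3 bond of chromone 12 with aryl delivery to C2, the β-carbon of the O1–C2=C3–C4=O enone; the palladium enolate is then protonated by water, so the catalyst turns over without a redox change. The closest known reaction type is the Pd/PyOx-catalysed asymmetric conjugate addition of arylboronic acids to chromones and cyclic enones, applied here to a larger boronic acid. No ring is closed; only the C2–C1′ bond forms. The C2 stereocentre is controlled by the ligand, whose oxazoline tert-butyl group differentiates the two faces of the coordinated chromone during insertion; by analogy with the facial sense of this ligand class on cyclic enones the (R)-ligand is expected to give (2S), and the antipode would be used if the sense proved opposite. The step needs chemoselectivity for the unsubstituted enone of 12 over the flavone enone inside 10, secured because the latter is β,β-disubstituted and conjugated to its aryl group; it also needs protonation of the enolate rather than β-hydride elimination or ring opening to the chalcone, secured by the aqueous, base-free medium. Transmetalation and insertion should be fast because the boron-bearing C1′ lies between two C–H positions, the bulky flavonyl group being meta.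

**Step 10**
Reactants: 13 octa-O-benzyl flavanone–flavone
Product: 14 (2S)-2-{5-[2-(3,4-dihydroxyphenyl)-5,7-dihydroxy-4-oxo-4H-chromen-8-yl]-3,4-dihydroxyphenyl}-5,7-dihydroxy-2,3-dihydro-4H-chromen-4-one (target)
Conditions: H2 (1 atm), 10% Pd/C, THF/MeOH, rt
Reagents that add atoms: none
Why: Hydrogenolysis of the eight benzyl ethers under neutral conditions, which should leave the flavone C2=C3 bond and both carbonyls intact and, in the absence of base, should not open the flavanone to the chalcone, so C2 is not scrambled.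

**Compound list**
1 | luteolin, 2-(3,4-dihydroxyphenyl)-5,7-dihydroxy-4H-chromen-4-one | O=c1cc(-c2ccc(O)c(O)c2)oc2cc(O)cc(O)c12 | starting material
2 | 5,7-bis(benzyloxy)-2-[3,4-bis(benzyloxy)phenyl]-4H-chromen-4-one | O=c1cc(-c2ccc(OCc3ccccc3)c(OCc3ccccc3)c2)oc2cc(OCc3ccccc3)cc(OCc3ccccc3)c12 | intermediate
3 | 5,7-bis(benzyloxy)-2-[3,4-bis(benzyloxy)phenyl]-8-iodo-4H-chromen-4-one | O=c1cc(-c2ccc(OCc3ccccc3)c(OCc3ccccc3)c2)oc2c(I)c(OCc3ccccc3)cc(OCc3ccccc3)c12 | intermediate
4 | 3-bromo-5-chloro-2-hydroxybenzaldehyde | O=Cc1cc(Cl)cc(Br)c1O | starting material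
5 | 3-bromo-5-chloro-2-hydroxyphenyl formate (not isolated) | O=COc1cc(Cl)cc(Br)c1O | intermediate
6 | 3-bromo-5-chlorobenzene-1,2-diol | Oc1cc(Cl)cc(Br)c1O | intermediate
7 | 1,2-bis(benzyloxy)-3-bromo-5-chlorobenzene | Brc1cc(Cl)cc(OCc2ccccc2)c1OCc1ccccc1 | intermediate
8 | 2-[2,3-bis(benzyloxy)-5-chlorophenyl]-4,4,5,5-tetramethyl-1,3,2-dioxaborolane | CC1(C)OB(OC1(C)C)c1cc(Cl)cc(OCc2ccccc2)c1OCc1ccccc1 | intermediate
9 | 5,7-bis(benzyloxy)-8-[2,3-bis(benzyloxy)-5-chlorophenyl]-2-[3,4-bis(benzyloxy)phenyl]-4H-chromen-4-one | O=c1cc(-c2ccc(OCc3ccccc3)c(OCc3ccccc3)c2)oc2c(-c3cc(Cl)cc(OCc4ccccc4)c3OCc3ccccc3)c(OCc3ccccc3)cc(OCc3ccccc3)c12 | intermediate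
10 | {3,4-bis(benzyloxy)-5-[5,7-bis(benzyloxy)-2-(3,4-bis(benzyloxy)phenyl)-4-oxo-4H-chromen-8-yl]phenyl}boronic acid | O=c1cc(-c2ccc(OCc3ccccc3)c(OCc3ccccc3)c2)oc2c(-c3cc(B(O)O)cc(OCc4ccccc4)c3OCc3ccccc3)c(OCc3ccccc3)cc(OCc3ccccc3)c12 | intermediate
11 | 5,7-dihydroxy-4H-chromen-4-one | O=c1ccoc2cc(O)cc(O)c12 | starting material
12 | 5,7-bis(benzyloxy)-4H-chromen-4-one | O=c1ccoc2cc(OCc3ccccc3)cc(OCc3ccccc3)c12 | intermediate
13 | (2S)-5,7-bis(benzyloxy)-2-{3,4-bis(benzyloxy)-5-[5,7-bis(benzyloxy)-2-(3,4-bis(benzyloxy)phenyl)-4-oxo-4H-chromen-8-yl]phenyl}-2,3-dihydro-4H-chromen-4-one | O=C1C[C@@H](c2cc(OCc3ccccc3)c(OCc3ccccc3)c(-c3c(OCc4ccccc4)cc(OCc4ccccc4)c4c(=O)cc(-c5ccc(OCc6ccccc6)c(OCc6ccccc6)c5)oc34)c2)Oc2cc(OCc3ccccc3)cc(OCc3ccccc3)c21 | intermediate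
14 | (2S)-2-{5-[2-(3,4-dihydroxyphenyl)-5,7-dihydroxy-4-oxo-4H-chromen-8-yl]-3,4-dihydroxyphenyl}-5,7-dihydroxy-2,3-dihydro-4H-chromen-4-one | O=C1C[C@@H](c2cc(O)c(O)c(-c3c(O)cc(O)c4c(=O)cc(-c5ccc(O)c(O)c5)oc34)c2)Oc2cc(O)cc(O)c21 | target

**Step count.** Total: 10 steps. Longest linear sequence: 7 steps (3, 4, 5, 6, 7, 9, 10).

**Steps most likely to fail**

Step 9. Insertion into the electron-rich 5,7-dialkoxychromone may be slow with the bulky chiral ligand, so protodeboronation of 10 could compete, and facial discrimination may be insufficient. The fallback sets out from 10 and 12 and returns at 13. The same C2–C1′ bond would be formed without asymmetric induction using the less hindered achiral catalyst Pd(OCOCF3)2/2,2′-bipyridine in aqueous ClCH2CH2Cl at 60 °C, giving the racemic octa-O-benzyl flavanone F1. Kinetic resolution by asymmetric transfer hydrogenation (RhCl(Cp*)[(R,R)-TsDPEN], HCO2H/Et3N, EtOAc, stopped near half conversion) would follow. The (R,R) catalyst is the antipode expected to reduce the (2R)-ketone faster, to the cis-(2R,4R)-flavan-4-ol F2, leaving the (2S)-ketone 13, which is separated by chromatography.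

Step 2. Iodination may occur at C6 (or C3) instead of C8, giving poor site selectivity. The fallback does not use 1 or 2; it sets out from commercial materials and returns at 3. Commercial 1-[4,6-bis(benzyloxy)-2-hydroxyphenyl]ethan-1-one F3 would be iodinated ortho to the chelated phenol (NIS, cat. TFA, MeCN) to 1-[4,6-bis(benzyloxy)-2-hydroxy-3-iodophenyl]ethan-1-one F4. Claisen–Schmidt condensation with commercial 3,4-bis(benzyloxy)benzaldehyde F5 (KOH, EtOH/THF) would give the (E)-2′-hydroxy-3′-iodochalcone F6. Oxidative cyclisation (cat. I2, DMSO, 120 °C) through the phenol oxygen next to iodine then places iodine at C8 of flavone 3 by construction.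

Step 6. Transmetalation and reductive elimination towards the tri-ortho-substituted biaryl may be slow, with protodeboronation of 8 and deiodination of 3 competing. The fallback sets out from 3 and 7 and returns at 9, with the coupling polarity reversed. Miyaura borylation of 3 (B2pin2, Pd(dppf)Cl2, KOAc, DMSO, 80 °C) would give 5,7-bis(benzyloxy)-2-[3,4-bis(benzyloxy)phenyl]-8-(4,4,5,5-tetramethyl-1,3,2-dioxaborolan-2-yl)-4H-chromen-4-one F7. This is coupled with bromide 7 (Pd(dppf)Cl2, K2CO3, dioxane/H2O, 90 °C) at C–Br in preference to C–Cl, giving 9 and making 8 unnecessary.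

**Further compounds**
F1 | step 9 | racemic 5,7-bis(benzyloxy)-2-{3,4-bis(benzyloxy)-5-[5,7-bis(benzyloxy)-2-(3,4-bis(benzyloxy)phenyl)-4-oxo-4H-chromen-8-yl]phenyl}-2,3-dihydro-4H-chromen-4-one | O=C1CC(c2cc(OCc3ccccc3)c(OCc3ccccc3)c(-c3c(OCc4ccccc4)cc(OCc4ccccc4)c4c(=O)cc(-c5ccc(OCc6ccccc6)c(OCc6ccccc6)c5)oc34)c2)Oc2cc(OCc3ccccc3)cc(OCc3ccccc3)c21
F2 | step 9 | 5,7-bis(benzyloxy)-8-{2,3-bis(benzyloxy)-5-[(2R,4R)-5,7-bis(benzyloxy)-4-hydroxy-3,4-dihydro-2H-chromen-2-yl]phenyl}-2-[3,4-bis(benzyloxy)phenyl]-4H-chromen-4-one (cis-flavan-4-ol) | O[C@@H]1C[C@H](c2cc(OCc3ccccc3)c(OCc3ccccc3)c(-c3c(OCc4ccccc4)cc(OCc4ccccc4)c4c(=O)cc(-c5ccc(OCc6ccccc6)c(OCc6ccccc6)c5)oc34)c2)Oc2cc(OCc3ccccc3)cc(OCc3ccccc3)c21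
F3 | step 2 | 1-[4,6-bis(benzyloxy)-2-hydroxyphenyl]ethan-1-one (commercial) | CC(=O)c1c(O)cc(OCc2ccccc2)cc1OCc1ccccc1
F4 | step 2 | 1-[4,6-bis(benzyloxy)-2-hydroxy-3-iodophenyl]ethan-1-one | CC(=O)c1c(O)c(I)c(OCc2ccccc2)cc1OCc1ccccc1
F5 | step 2 | 3,4-bis(benzyloxy)benzaldehyde (commercial) | O=Cc1ccc(OCc2ccccc2)c(OCc2ccccc2)c1
F6 | step 2 | (E)-1-[4,6-bis(benzyloxy)-2-hydroxy-3-iodophenyl]-3-[3,4-bis(benzyloxy)phenyl]prop-2-en-1-one | O=C(/C=C/c1ccc(OCc2ccccc2)c(OCc2ccccc2)c1)c1c(O)c(I)c(OCc2ccccc2)cc1OCc1ccccc1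
F7 | step 6 | 5,7-bis(benzyloxy)-2-[3,4-bis(benzyloxy)phenyl]-8-(4,4,5,5-tetramethyl-1,3,2-dioxaborolan-2-yl)-4H-chromen-4-one | O=c1cc(-c2ccc(OCc3ccccc3)c(OCc3ccccc3)c2)oc2c(B3OC(C)(C)C(C)(C)O3)c(OCc3ccccc3)cc(OCc3ccccc3)c12
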